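## The problem

Target 19 is a (2R,3R)-dihydroflavonol. A phloroglucinol-type ring A is fused to a pyranone ring C that carries the 4-hydroxy-3-methoxyphenyl ring B at C2 and a hydroxyl at C3, and of four hydroxyls only O7 is prenylated. The two stereocentres are adjacent and trans (both substituents equatorial), which is the more stable arrangement. C3 can therefore direct C2 during construction, and in the final compound C2 can in principle be corrected through reversible O1–C2 opening assisted by the free para hydroxyl of ring B. C3, alpha to the C4 ketone, cannot be repaired once it is lost. At the ketone oxidation level both centres are base-labile (enolisation at C3, retro-oxa-Michael opening of O1–C2), and the beta-hydroxy ketone is easily dehydrogenated, so the C4 carbonyl should appear late and be handled under neutral or buffered conditions. The prenyl ether does not survive hydrogenolysis, strong acid or quinone oxidants, so it must be installed near the end, at a point where O7 can be told apart from O5, O3 and the ring B phenol. The feature that opens the route is that C4 is bonded to C4a, ortho to the O1-bearing C8a, with further donor oxygens at C5 and C7. With C4 taken back to a methylene, C4 is the methide carbon of a ring A ortho-quinone methide, C3 with its oxygen is the alpha carbon of an alpha-oxy aldehyde enamine, and C2 is the aldehyde carbon that O1 captures as a lactol.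

## Retrosynthesis

**O–Si and O7–prenyl (19 ⇒ 18 ⇒ 16 + 17).** The silyl ether on the ring B phenol is cut first, then the O7–CH2 bond to prenyl bromide 17. Prenylation is placed after every reductive and oxidative step because the allylic ether tolerates neither. In triol 16, O7 is the most acidic hydroxyl (para to C4=O), O5 is tied up in a hydrogen bond to the ketone and O3 is an aliphatic alcohol. Only the ring B phenol could compete, so it alone stays protected, as a triisopropylsilyl ether that comes off with buffered fluoride. The forward steps must be a mono-O-alkylation and a neutral desilylation.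

**Three O–benzyl bonds (16 ⇒ 15).** O3, O5 and O7 are all masked as benzyl ethers so that one neutral hydrogenolysis frees them together. Benzyl ethers withstand the Grignard, Mitsunobu, DDQ and periodinane steps, and the O3 benzyl group arrives with the aldehyde building block. Silyl or acyl groups at these positions would need separate introduction and removal.

**C4 oxidation level (15 ⇒ 14 ⇒ 13).** The C4 carbonyl is taken back through alcohol 14 to the methylene of flavan 13. This costs two forward steps but is what turns ring A into an ortho-quinone methide precursor. Carrying the C4 oxygen from the start would lead back to chalcone-type cuts, where both stereocentres have to be added to an enone. In the forward direction C4–H is the most hydridic bond of 13, since its cation is stabilised by O1, O5 and O7.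

**O1–C2 and C2–aryl (13 ⇒ 12 ⇒ 8 + 11).** Ring C of 13 is opened at O1–C2 to the syn carbinol 12, and 12 is cut between C2 and ring B into lactol 8 and aryl Grignard reagent 11. The neighbouring option was to keep the ring closed, ionise an anomeric ester of 8 and add an aryl-metal to the cyclic oxocarbenium ion. It was set aside for two reasons. The facial preference of a 3-alkoxychroman-2-ylium ion is not secure, because a pseudo-equatorial alkoxy group with axial attack leads to the 2,3-cis product. Ring A is also a strong Friedel–Crafts nucleophile towards such a cation. In the chosen sequence C3 controls C2 through two well-understood events: chelation-controlled addition to the alpha-benzyloxy aldehyde (syn), then Mitsunobu closure with inversion (trans). The precursors are two fragments of similar size.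

**C3–C4 and O1–C2 of the lactol (8 ⇒ 4 + 5, through 6 and 7).** Lactol 8 is cut at C3–C4 and at the hemiacetal O1–C2 bond. This gives sulfone 4, a bench-stable source of ortho-quinone methide 6, and benzyloxyacetaldehyde 5. The cut removes the ring and the only stereocentre of 8 in one operation and leaves an achiral phenol and a two-carbon aldehyde. The forward reaction must form the C–C bond with high enantiofacial control at C3 and stop after one addition. Lactol closure of the open form 7 provides the stop.

**Feeding the fragments (4 ⇒ 3 ⇒ 2 ⇒ 1; 11 ⇒ 10 ⇒ 9).** Sulfone 4 comes from salicyl alcohol 3 by exchange of the benzylic hydroxyl for sulfinate, 3 from aldehyde 2 by reduction, and 2 from 2,4,6-trihydroxybenzaldehyde 1 by selective dibenzylation. The aldehyde carbon of 1 becomes C4. Grignard reagent 11 is made in the flask from bromide 10, the silyl ether of 4-bromo-2-methoxyphenol 9.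

## Roads not taken

Alternative 1: The cut is C2–C3. Flavanone A1 would arise when diazoketone A2 is decomposed by whichever enantiomer of Rh2(PTTL)4 delivers the (2S) product and the carbene inserts into a benzylic C–H bond of the O1–CH2–aryl ether, closing ring C and setting C2.
- Merits: the C4 carbonyl and the prenyl ether are present from the start, so neither a benzylic oxidation nor a benzyl/hydrogenolysis cycle is needed, and the route would be clearly shorter than the twelve steps proposed here.
- Weak points: the insertion must close a six-membered ring, while the carbene can instead attack the lone pair of O1 to give a five-membered oxonium ylide that undergoes a Stevens-type benzyl shift. Cycloaddition into ring B and cyclopropanation of the prenyl alkene also compete.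
- More seriously, A1 still lacks the C3 oxygen. Adding it by enolate oxidation means making a flavanone enolate, which opens to a chalcone-type enone and erases C2, and using oxidants that also attack the prenyl alkene.
- Comparison: Alternative 1 wins on step count and protecting-group economy. Against this, the chosen plan installs the C3 oxygen with its configuration in the ring-forming step, so the stereocentre that cannot be repaired is never left to a late enolate oxidation.

Alternative 2: The cut is C8–C8a and C4a–C5, so ring A is built last. Diene A5 would add across the C4a=C8a bond of sulfinyl dihydropyranone A4, and loss of the sulfinyl, methoxy and silyl groups would aromatise ring A to give A3 with free O5 and O7.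
- Merits: both stereocentres and the C4 ketone exist before ring A, and A3 needs only prenylation and desilylation. That endgame is shorter than the five steps that follow flavan 13 here.
- Weak points: the difficulty moves into A4, an enantiopure trans-2-aryl-3-silyloxy-dihydropyranone with an extra sulfinyl group. It needs its own multi-step asymmetric synthesis, which none of the simple starting materials supports.
- The dienophile is a vinylogous ester, electron-rich at the carbon that must accept the diene terminus. A4 can also open by retro-oxa-Michael reaction or epimerise at C3 under the activation the cycloaddition and aromatisation require.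
- Comparison: Alternative 2 has the better endgame. The chosen plan offers a three-step access to its key precursor 4, a key step with direct precedent and a shorter route overall.

Alternative 3: The cut is C4a–C4, C4–C3 and O1–C2. Flavone A6 would form in one step from iodophenol A7, alkyne A8 and carbon monoxide A9 under PdCl2(PPh3)2 and a secondary amine.
- Merits: this is the most convergent assembly of the skeleton, with three bonds formed in one reliable step and protecting groups that match those used here.
- Weak points: A6 is planar and has neither stereocentre. Reaching a trans-dihydroflavonol of defined absolute configuration needs an asymmetric conjugate reduction, whose flavanone product racemises by ring opening, followed by diastereoselective C3 hydroxylation.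
- The enantiodetermining step on a 5-oxygenated flavone is poorly supported, and five-membered closure of the alkynone competes with the six-membered mode.
- Comparison: Alternative 3 is better for building the carbon framework. The chosen plan spends more steps on the framework but addresses absolute and relative configuration directly.

Key step: step 4

Remark: the anomeric centre of 8 and C4 of 14 are carried as mixtures, since both are removed or become trigonal later. The catalyst enantiomer is assigned from the usual model of attack on the E-anti enamine opposite the diaryl(silyloxy)methyl group.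

## Route

Step 1
Reactants: 1 2,4,6-trihydroxybenzaldehyde
Product: 2 2,4-bis(benzyloxy)-6-hydroxybenzaldehyde
Conditions: BnBr (2.1 equiv), K2CO3, DMF, 0 °C to rt
Reagents that add atoms: benzyl bromide, BrCc1ccccc1
Why: Williamson etherification; the hydroxyl para to the formyl group and one ortho hydroxyl are alkylated, while the last ortho hydroxyl is held in a hydrogen bond to the carbonyl and reacts much more slowly, so controlled stoichiometry should stop at the dibenzyl ether.

Step 2
Reactants: 2 2,4-bis(benzyloxy)-6-hydroxybenzaldehyde
Product: 3 3,5-bis(benzyloxy)-2-(hydroxymethyl)phenol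
Conditions: NaBH4, THF/MeOH, 0 °C
Reagents that add atoms: none
Why: Hydride reduction of the salicylaldehyde; run cold and briefly because the electron-rich salicyl alcohol ionises easily, and 3 is carried on crude.

Step 3
Reactants: 3 3,5-bis(benzyloxy)-2-(hydroxymethyl)phenol
Product: 4 3,5-bis(benzyloxy)-2-[(4-methylphenyl)sulfonylmethyl]phenol
Conditions: p-TolSO2Na (3 equiv), AcOH/H2O, rt
Reagents that add atoms: sodium 4-methylbenzenesulfinate, [Na+].[O-]S(=O)c1ccc(C)cc1
Why: Acid-promoted ionisation of the benzylic alcohol to the ring-A-stabilised cation (protonated quinone methide) and S-alkylation of sulfinate; any O-sulfinate ester re-ionises and funnels to the sulfone, and excess sulfinate should outrun self-condensation.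

Step 4
Reactants: 4 3,5-bis(benzyloxy)-2-[(4-methylphenyl)sulfonylmethyl]phenol, 5 benzyloxyacetaldehyde
Product: 8 (3S)-3,5,7-tris(benzyloxy)chroman-2-ol (both anomers), via ortho-quinone methide 6 (not isolated), via open-chain hydroxy aldehyde 7 (not isolated)
Conditions: 5 (1.5 equiv), (R)-2-[diphenyl(trimethylsilyloxy)methyl]pyrrolidine (20 mol %), Na2CO3, CH2Cl2, 0 °C to rt
Reagents that add atoms: none
Why: Carbonate removes the phenolic proton of 4 and sulfinate is expelled by 1,4-elimination to give methide 6, which the C5 and C7 alkoxy groups stabilise enough to form under these mild conditions. Aldehyde 5 condenses with the diarylprolinol silyl ether to the E-anti enamine, whose alpha carbon adds to the methide carbon of 6 in a Michael-type 1,4-addition that forms C3–C4 and rearomatises ring A; hydrolysis of the iminium ion releases 7 and the catalyst. The phenol of 7 then adds to the aldehyde in a 6-exo-trig hemiacetalisation that forms O1–C2 and closes ring C. The closest known reaction type is the aminocatalytic Michael addition/hemiacetalisation of aldehydes with ortho-quinone methides generated in situ from 2-(sulfonylmethyl)phenols, which gives 3-substituted chroman-2-ols. C3 is the only controlled centre: the diphenyl(silyloxy)methyl group blocks one enamine face, and with the (R)-catalyst attack on the open face is predicted to give (3S), while the anomeric centre is left uncontrolled. The step needs C- over N-alkylation and a single addition: amine and sulfinate adducts of the stabilised methide can revert whereas the C–C bond cannot, and lactol closure takes the product out of the enamine manifold, which also shields C3 from epimerisation.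

Step 5
Reactants: 9 4-bromo-2-methoxyphenol
Product: 10 (4-bromo-2-methoxyphenoxy)triisopropylsilane
Conditions: i-Pr3SiCl, imidazole, DMF, rt
Reagents that add atoms: chlorotriisopropylsilane, CC(C)[Si](Cl)(C(C)C)C(C)C
Why: Imidazole-promoted silylation of the phenol; the hindered aryl silyl ether tolerates Grignard formation, DDQ, hydrogenolysis and carbonate in acetone, and is removed by fluoride at the end.

Step 6
Reactants: 8 (3S)-3,5,7-tris(benzyloxy)chroman-2-ol, 10 (4-bromo-2-methoxyphenoxy)triisopropylsilane
Product: 12 (1S,2S)-2-(benzyloxy)-3-[2,4-bis(benzyloxy)-6-hydroxyphenyl]-1-[3-methoxy-4-(triisopropylsilyloxy)phenyl]propan-1-ol, via arylmagnesium bromide 11 (not isolated)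
Conditions: 10, Mg, I2 (cat.), Et2O, reflux (11, 3 equiv); then 8, CH2Cl2, −78 to 0 °C; aq NH4Cl
Reagents that add atoms: none
Why: Grignard addition to a lactol: the first equivalent of 11 deprotonates 8, which opens to the magnesium phenoxide of aldehyde 7, and a second equivalent adds under Cram-chelate control (magnesium bridging the carbonyl and alpha-benzyloxy oxygens, attack anti to the CH2-aryl branch), which should set the carbinol 1,2-syn, that is (1S).

Step 7
Reactants: 12 (1S,2S)-2-(benzyloxy)-3-[2,4-bis(benzyloxy)-6-hydroxyphenyl]-1-[3-methoxy-4-(triisopropylsilyloxy)phenyl]propan-1-ol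
Product: 13 (2R,3S)-3,5,7-tris(benzyloxy)-2-[3-methoxy-4-(triisopropylsilyloxy)phenyl]chromane
Conditions: PPh3, DIAD, THF, 0 °C to rt
Reagents that add atoms: none
Why: Intramolecular Mitsunobu etherification: the phenol displaces the benzylic oxyphosphonium group in a 6-exo-tet closure with inversion, turning the (1S) carbinol into (2R) and giving the 2,3-trans flavan; any ionisation at the electron-rich benzylic carbon should also favour the diequatorial trans product.

Step 8
Reactants: 13 (2R,3S)-3,5,7-tris(benzyloxy)-2-[3-methoxy-4-(triisopropylsilyloxy)phenyl]chromane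
Product: 14 (2R,3S,4RS)-3,5,7-tris(benzyloxy)-2-[3-methoxy-4-(triisopropylsilyloxy)phenyl]chroman-4-ol
Conditions: DDQ (1.5 equiv), CH2Cl2/H2O, rt
Reagents that add atoms: water, O
Why: DDQ benzylic oxidation: hydride is abstracted from C4, whose cation is stabilised by O1, O5 and O7 (known for per-O-benzylated flavan-3-ols), and water captures the cation; the C4 epimers converge in the next step, and benzyl and aryl silyl ethers are inert.

Step 9
Reactants: 14 (2R,3S,4RS)-3,5,7-tris(benzyloxy)-2-[3-methoxy-4-(triisopropylsilyloxy)phenyl]chroman-4-ol
Product: 15 (2R,3R)-3,5,7-tris(benzyloxy)-2-[3-methoxy-4-(triisopropylsilyloxy)phenyl]chroman-4-one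
Conditions: Dess–Martin periodinane, NaHCO3, CH2Cl2, 0 °C to rt
Reagents that add atoms: none
Why: Dess–Martin oxidation of the benzylic alcohol under bicarbonate buffer; the near-neutral conditions avoid epimerisation at C3 and ionisation of the acid-labile C4 alcohol.

Step 10
Reactants: 15 (2R,3R)-3,5,7-tris(benzyloxy)-2-[3-methoxy-4-(triisopropylsilyloxy)phenyl]chroman-4-one
Product: 16 (2R,3R)-3,5,7-trihydroxy-2-[3-methoxy-4-(triisopropylsilyloxy)phenyl]chroman-4-one
Conditions: H2 (1 atm), Pd/C, EtOAc/MeOH, rt
Reagents that add atoms: none
Why: Catalytic hydrogenolysis of the three benzyl ethers; the aryl ketone, conjugated to the electron-rich ring and hydrogen-bonded to O5, and the aryl silyl ether should not be reduced, and the neutral medium leaves C2 and C3 untouched.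

Step 11
Reactants: 16 (2R,3R)-3,5,7-trihydroxy-2-[3-methoxy-4-(triisopropylsilyloxy)phenyl]chroman-4-one, 17 prenyl bromide (1-bromo-3-methylbut-2-ene)
Product: 18 (2R,3R)-3,5-dihydroxy-2-[3-methoxy-4-(triisopropylsilyloxy)phenyl]-7-[(3-methylbut-2-en-1-yl)oxy]chroman-4-one
Conditions: 17 (1.05 equiv), K2CO3 (1.1 equiv), acetone, rt
Reagents that add atoms: none
Why: Williamson alkylation selective for O7, the most acidic hydroxyl (para to the C4 carbonyl); O5 is hydrogen-bonded to the ketone, O3 is a far less acidic secondary alcohol and the ring B phenol is silylated, while one equivalent of mild base at room temperature limits ring opening.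

Step 12
Reactants: 18 (2R,3R)-3,5-dihydroxy-2-[3-methoxy-4-(triisopropylsilyloxy)phenyl]-7-[(3-methylbut-2-en-1-yl)oxy]chroman-4-one
Product: 19 (2R,3R)-3,5-dihydroxy-2-(4-hydroxy-3-methoxyphenyl)-7-[(3-methylbut-2-en-1-yl)oxy]chroman-4-one
Conditions: Bu4NF, AcOH, THF, 0 °C
Reagents that add atoms: none
Why: Fluoride cleavage of the aryl silyl ether, buffered with acetic acid so that no basic phenoxide or fluoride epimerises C2 or C3 or opens ring C; the prenyl ether is inert.

## Compound list

1 | 2,4,6-trihydroxybenzaldehyde | O=Cc1c(O)cc(O)cc1O | starting material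
2 | 2,4-bis(benzyloxy)-6-hydroxybenzaldehyde | O=Cc1c(O)cc(OCc2ccccc2)cc1OCc1ccccc1 | intermediate
3 | 3,5-bis(benzyloxy)-2-(hydroxymethyl)phenol | OCc1c(O)cc(OCc2ccccc2)cc1OCc1ccccc1 | intermediate
4 | 3,5-bis(benzyloxy)-2-[(4-methylphenyl)sulfonylmethyl]phenol | Cc1ccc(S(=O)(=O)Cc2c(O)cc(OCc3ccccc3)cc2OCc2ccccc2)cc1 | intermediate
5 | benzyloxyacetaldehyde | O=CCOCc1ccccc1 | starting material
6 | 3,5-bis(benzyloxy)-6-methylidenecyclohexa-2,4-dien-1-one (ortho-quinone methide) | C=C1C(=O)C=C(OCc2ccccc2)C=C1OCc1ccccc1 | intermediate
7 | (2S)-2-(benzyloxy)-3-[2,4-bis(benzyloxy)-6-hydroxyphenyl]propanal | O=C[C@@H](OCc1ccccc1)Cc1c(O)cc(OCc2ccccc2)cc1OCc1ccccc1 | intermediate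
8 | (3S)-3,5,7-tris(benzyloxy)chroman-2-ol (both anomers) | OC1Oc2cc(OCc3ccccc3)cc(OCc3ccccc3)c2C[C@@H]1OCc1ccccc1 | intermediate
9 | 4-bromo-2-methoxyphenol | COc1cc(Br)ccc1O | starting material
10 | (4-bromo-2-methoxyphenoxy)triisopropylsilane | COc1cc(Br)ccc1O[Si](C(C)C)(C(C)C)C(C)C | intermediate
11 | [3-methoxy-4-(triisopropylsilyloxy)phenyl]magnesium bromide | COc1cc([Mg]Br)ccc1O[Si](C(C)C)(C(C)C)C(C)C | intermediate
12 | (1S,2S)-2-(benzyloxy)-3-[2,4-bis(benzyloxy)-6-hydroxyphenyl]-1-[3-methoxy-4-(triisopropylsilyloxy)phenyl]propan-1-ol | COc1cc([C@H](O)[C@@H](OCc2ccccc2)Cc2c(O)cc(OCc3ccccc3)cc2OCc2ccccc2)ccc1O[Si](C(C)C)(C(C)C)C(C)C | intermediate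
13 | (2R,3S)-3,5,7-tris(benzyloxy)-2-[3-methoxy-4-(triisopropylsilyloxy)phenyl]chromane | COc1cc([C@H]2Oc3cc(OCc4ccccc4)cc(OCc4ccccc4)c3C[C@@H]2OCc2ccccc2)ccc1O[Si](C(C)C)(C(C)C)C(C)C | intermediate
14 | (2R,3S,4RS)-3,5,7-tris(benzyloxy)-2-[3-methoxy-4-(triisopropylsilyloxy)phenyl]chroman-4-ol | COc1cc([C@H]2Oc3cc(OCc4ccccc4)cc(OCc4ccccc4)c3C(O)[C@@H]2OCc2ccccc2)ccc1O[Si](C(C)C)(C(C)C)C(C)C | intermediate
15 | (2R,3R)-3,5,7-tris(benzyloxy)-2-[3-methoxy-4-(triisopropylsilyloxy)phenyl]chroman-4-one | COc1cc([C@H]2Oc3cc(OCc4ccccc4)cc(OCc4ccccc4)c3C(=O)[C@@H]2OCc2ccccc2)ccc1O[Si](C(C)C)(C(C)C)C(C)C | intermediate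
16 | (2R,3R)-3,5,7-trihydroxy-2-[3-methoxy-4-(triisopropylsilyloxy)phenyl]chroman-4-one | COc1cc([C@H]2Oc3cc(O)cc(O)c3C(=O)[C@@H]2O)ccc1O[Si](C(C)C)(C(C)C)C(C)C | intermediate
17 | prenyl bromide (1-bromo-3-methylbut-2-ene) | CC(C)=CCBr | starting material
18 | (2R,3R)-3,5-dihydroxy-2-[3-methoxy-4-(triisopropylsilyloxy)phenyl]-7-[(3-methylbut-2-en-1-yl)oxy]chroman-4-one | COc1cc([C@H]2Oc3cc(OCC=C(C)C)cc(O)c3C(=O)[C@@H]2O)ccc1O[Si](C(C)C)(C(C)C)C(C)C | intermediate
19 | (2R,3R)-3,5-dihydroxy-2-(4-hydroxy-3-methoxyphenyl)-7-[(3-methylbut-2-en-1-yl)oxy]chroman-4-one | COc1cc([C@H]2Oc3cc(OCC=C(C)C)cc(O)c3C(=O)[C@@H]2O)ccc1O | target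

## Step count and uncertain steps

Total: 12 steps. Longest linear sequence: 11 steps (steps 1–4 and 6–12, from 1 to 19); step 5 is a one-step side branch.

**Step 4 (key step).**
- Most likely failure: the secondary amine catalyst is captured by the methide (N-alkylation), stalling turnover while the methide oligomerises. Enantiofacial discrimination may also be incomplete, because an alpha-alkoxy enamine can populate more than one geometry.
- Fallback (auxiliary control instead of catalyst control, from 4 back to 8): the sodium enolate of (R)-4-benzyl-3-[(benzyloxy)acetyl]oxazolidin-2-one F1 (NaN(SiMe3)2, THF, −78 °C) is combined with the sodium phenoxide of 4. On warming, the phenoxide sheds sulfinate and the chelated enolate adds to the methide on the face away from the auxiliary benzyl group. This gives (R)-4-benzyl-3-[(2S)-2-(benzyloxy)-3-[2,4-bis(benzyloxy)-6-hydroxyphenyl]propanoyl]oxazolidin-2-one F2. The phenoxide then acylates itself at the exocyclic carbonyl, releasing the oxazolidinone and closing (3S)-3,5,7-tris(benzyloxy)chroman-2-one F3. Reduction with (i-Bu)2AlH at −78 °C returns lactol 8.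

**Step 6.**
- Most likely failure: incomplete chelation control, with Felkin–Anh addition or reaction through a phenoxide-bound aggregate giving the anti carbinol, which step 7 would convert into the 2,3-cis flavan. Enolisation of the aldehyde by the basic reagent would also erode C3.
- Fallback (carbinol set by reduction instead of addition, from 8 back to 12): Ag2CO3 on Celite oxidises the lactol to (3S)-3,5,7-tris(benzyloxy)chroman-2-one F3. The aryllithium from 10 (n-BuLi, THF, −78 °C, inverse addition) opens it to the keto phenol (2S)-2-(benzyloxy)-3-[2,4-bis(benzyloxy)-6-hydroxyphenyl]-1-[3-methoxy-4-(triisopropylsilyloxy)phenyl]propan-1-one F4. Reduction with LiBH(s-Bu)3 under Felkin–Anh control (benzyloxy group anti to the incoming hydride) gives the syn carbinol 12.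

**Step 8.**
- Most likely failure: the C4 cation is trapped by the nucleophilic ring A of a second molecule (C–C dimerisation) instead of by water, or hydride is abstracted at C2, which is benzylic to ring B.
- Fallback (acetoxylation instead of hydride abstraction, from 13 back to 14): Pb(OAc)4 in benzene introduces an acetoxy group at C4 to give (2R,3R,4RS)-3,5,7-tris(benzyloxy)-2-[3-methoxy-4-(triisopropylsilyloxy)phenyl]chroman-4-yl acetate F5. (i-Bu)2AlH at −78 °C then removes the acetyl group to give alcohol 14.

**Step 3 (with the lability of 3 from step 2).**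
- Most likely failure: Friedel–Crafts self-condensation of the benzylic cation with the very nucleophilic ring A, or over-reduction to the cresol during step 2, before sulfinate can trap the cation.
- Fallback (amine instead of hydroxyl as leaving group, from 2 back to 4): reductive amination of 2 with Me2NH and NaBH(OAc)3 gives the stable Mannich base 3,5-bis(benzyloxy)-2-[(dimethylamino)methyl]phenol F6. Methyl iodide converts it into [2,4-bis(benzyloxy)-6-hydroxyphenyl]-N,N,N-trimethylmethanaminium iodide F7. Warming F7 with sodium 4-methylbenzenesulfinate in MeCN releases the methide under neutral conditions and gives sulfone 4.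

**Step 11.**
- Most likely failure: alkylation at O5 or O3, C-prenylation of ring A at C6 or C8 through the ambident phenoxide, or base-induced opening of ring C.
- Fallback (base-free etherification, from 16 directly to 18): Mitsunobu reaction with 3-methylbut-2-en-1-ol, PPh3 and DIAD in THF at 0 °C, which engages only the most acidic phenol and makes no new intermediate.

## Further compounds

F1 | step 4 | (R)-4-benzyl-3-[(benzyloxy)acetyl]oxazolidin-2-one | O=C(COCc1ccccc1)N1[C@H](Cc2ccccc2)COC1=O
F2 | step 4 | (R)-4-benzyl-3-[(2S)-2-(benzyloxy)-3-[2,4-bis(benzyloxy)-6-hydroxyphenyl]propanoyl]oxazolidin-2-one | O=C([C@@H](OCc1ccccc1)Cc1c(O)cc(OCc2ccccc2)cc1OCc1ccccc1)N1[C@H](Cc2ccccc2)COC1=O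
F3 | step 4 | (3S)-3,5,7-tris(benzyloxy)chroman-2-one | O=C1Oc2cc(OCc3ccccc3)cc(OCc3ccccc3)c2C[C@@H]1OCc1ccccc1
F4 | step 6 | (2S)-2-(benzyloxy)-3-[2,4-bis(benzyloxy)-6-hydroxyphenyl]-1-[3-methoxy-4-(triisopropylsilyloxy)phenyl]propan-1-one | COc1cc(C(=O)[C@@H](OCc2ccccc2)Cc2c(O)cc(OCc3ccccc3)cc2OCc2ccccc2)ccc1O[Si](C(C)C)(C(C)C)C(C)C
F5 | step 8 | (2R,3R,4RS)-3,5,7-tris(benzyloxy)-2-[3-methoxy-4-(triisopropylsilyloxy)phenyl]chroman-4-yl acetate | COc1cc([C@H]2Oc3cc(OCc4ccccc4)cc(OCc4ccccc4)c3C(OC(C)=O)[C@@H]2OCc2ccccc2)ccc1O[Si](C(C)C)(C(C)C)C(C)C
F6 | step 3 | 3,5-bis(benzyloxy)-2-[(dimethylamino)methyl]phenol | CN(C)Cc1c(O)cc(OCc2ccccc2)cc1OCc1ccccc1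
F7 | step 3 | [2,4-bis(benzyloxy)-6-hydroxyphenyl]-N,N,N-trimethylmethanaminium iodide | C[N+](C)(C)Cc1c(O)cc(OCc2ccccc2)cc1OCc1ccccc1.[I-]
F0 | step 11 | none | none
A1 | alternative 1 | (2S)-5-(tert-butyldimethylsilyloxy)-2-[3-methoxy-4-(triisopropylsilyloxy)phenyl]-7-[(3-methylbut-2-en-1-yl)oxy]chroman-4-one | COc1cc([C@H]2Oc3cc(OCC=C(C)C)cc(O[Si](C)(C)C(C)(C)C)c3C(=O)C2)ccc1O[Si](C(C)C)(C(C)C)C(C)C
A2 | alternative 1 | 1-[2-(tert-butyldimethylsilyloxy)-6-{[3-methoxy-4-(triisopropylsilyloxy)phenyl]methoxy}-4-[(3-methylbut-2-en-1-yl)oxy]phenyl]-2-diazoethan-1-one | COc1cc(COc2cc(OCC=C(C)C)cc(O[Si](C)(C)C(C)(C)C)c2C(=O)C=[N+]=[N-])ccc1O[Si](C(C)C)(C(C)C)C(C)C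
A3 | alternative 2 | (2R,3R)-3-(tert-butyldimethylsilyloxy)-2-[4-(tert-butyldimethylsilyloxy)-3-methoxyphenyl]-5,7-dihydroxychroman-4-one | COc1cc([C@H]2Oc3cc(O)cc(O)c3C(=O)[C@@H]2O[Si](C)(C)C(C)(C)C)ccc1O[Si](C)(C)C(C)(C)C
A4 | alternative 2 | (2R,3R)-3-(tert-butyldimethylsilyloxy)-2-[4-(tert-butyldimethylsilyloxy)-3-methoxyphenyl]-5-(phenylsulfinyl)-2,3-dihydro-4H-pyran-4-one | COc1cc([C@H]2OC=C(S(=O)c3ccccc3)C(=O)[C@@H]2O[Si](C)(C)C(C)(C)C)ccc1O[Si](C)(C)C(C)(C)C
A5 | alternative 2 | 1-methoxy-1,3-bis(trimethylsilyloxy)buta-1,3-diene | COC(O[Si](C)(C)C)=CC(=C)O[Si](C)(C)C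
A6 | alternative 3 | 5,7-bis(benzyloxy)-2-[3-methoxy-4-(triisopropylsilyloxy)phenyl]-4H-chromen-4-one | COc1cc(-c2cc(=O)c3c(OCc4ccccc4)cc(OCc4ccccc4)cc3o2)ccc1O[Si](C(C)C)(C(C)C)C(C)C
A7 | alternative 3 | 3,5-bis(benzyloxy)-2-iodophenol | Oc1cc(OCc2ccccc2)cc(OCc2ccccc2)c1I
A8 | alternative 3 | (4-ethynyl-2-methoxyphenoxy)triisopropylsilane | COc1cc(C#C)ccc1O[Si](C(C)C)(C(C)C)C(C)C
A9 | alternative 3 | carbon monoxide | [C-]#[O+]
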